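## Analysis of the target

Tetraphlorethol C is an open chain of four benzene rings joined by three diaryl ether oxygens. Lettering the rings A to D from the 3,5-dihydroxyphenyl end, the ether oxygens join carbon 1 of ring A to B1, B4 to C1 and C4 to D1. There is no further ring and no stereocentre, so the problem is one of constitution only: nine free hydroxyls (on carbons 3 and 5 of ring A and on B2, B6, C2, C6, D2, D4 and D6) and three ether oxygens at fixed positions. Every ring is a phloroglucinol or a 1,2,3,5-tetraoxygenated benzene, so the free compound autoxidises easily (above all in base), is attacked at ring carbon by stray electrophiles, and can lose its aryl ethers in strong acid through protonation on carbon. The difficulty sits at the ether carbons B1, C1 and D1: each is flanked by two oxygen-bearing carbons, so it is crowded and, in the natural oxidation pattern, far too electron-rich for nucleophilic substitution and a poor partner for copper-mediated coupling. Rings B, C and D are also nearly identical, which calls for an iterative assembly with firm control of chain length. The strategy rests on this flanking pattern: B1, C1 and D1 each lie between two hydroxylated carbons (B2/B6, C2/C6, D2/D6), and a phenolic hydroxyl can be derived from a formyl group by Baeyer–Villiger oxidation. With formyl groups at those six positions the three hindered carbons become the most electrophilic sites of their rings and take up an aryloxide by loss of a C–F bond, while the oxygen para to each (B4, C4, D4) serves as nucleophile for the next ring; ring A, with meta oxygens only, enters as a plain phenol.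

## Retrosynthetic reasoning

Target 16 to 15. The two benzyl C–O bonds on ring A are cut last. A neutral hydrogenolysis lets the free nonaphenol appear without acid, base or an electrophilic by-product, and benzyl ethers on ring A tolerate everything before it.

15 to 12. The six C–O bonds at B2, B6, C2, C6, D2 and D6 are traced back to six C–CHO bonds. This is the polarity inversion of the plan: the hydroxyls that make B1, C1 and D1 unreactive are replaced by acceptors that make them reactive. The forward reaction has to insert oxygen at all six formyl groups (hexaformate 13), transfer the formyl groups to solvent (14) and remove the D4 acetal, which is done in the same acidic operation so that the polyphenol is never handled in base.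

12 to 11 and 6. The C4–O–D1 ether is cut on the D1 side. D1 carries two ortho formyl groups and is the only activated carbon of that bond, whereas C4 is meta to its own formyl groups and cannot act as electrophile. The forward reaction is displacement of the C–F bond of 6 by the phenoxide of 11.

11 to 10, and 10 to 9 and 6. The D4-type acetal on the terminal ring of 10 is the masked nucleophile. Removing it and cutting B4–O–C1 on the C1 side repeats the same disconnection with the same building block 6.

9 to 8, and 8 to 7 and 6. A third use of the disconnection cuts the ether between ring A and B1 on the B1 side. Ring A arrives as phenol 7, whose ether carbon is unhindered, so this is the easiest of the three bonds and is made first.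

6 back to 1. Block 6 needs fluorine between two formyl groups and a protected oxygen para to fluorine. Phenol 1 has the fluorine, the oxygen and two methyl groups at exactly these positions, so only the oxidation level of the methyl groups must change (1 to 2 to 3 to 4). The acetate that shields the ring during radical bromination cannot survive a phenoxide, so it is exchanged (4 to 5 to 6) for an acetal that is stable to carbonate and is cleaved by acid in the presence of aldehydes and benzyl ethers.

## Alternatives that were turned down

Alternative 1: Ring D is taken apart at D2–D3 and D5–D6 into two three-carbon pieces. One is the malonate A2, which carries the whole A–B–C aryloxy group on its central carbon (D2, D1, D6). The other is dimethyl 3-oxopentanedioate A3 (D3, D4, D5). In the forward key step, under alkoxide base, the two α-carbons of A3 would be acylated by the two ester groups of A2 and the product would enolise to the phloroglucinol diester A1.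
- For it: the most oxidation-prone ring is made last and arrives with three free hydroxyls. The D1 ether oxygen is attached at an sp3 carbon before the ring exists, so no arylation of a doubly flanked position is needed for that bond.
- Against it: this solves one of the three hindered ethers only. The A–B–C part of A2 still contains the ether between ring A and B1 and the B4–O–C1 ether, for which the annulation offers nothing unless it is repeated on ever larger malonates. A2 has an acidic methine and would sit as an enolate whose esters acylate poorly, while A3 self-condenses readily. After A1, two decarboxylations and six ether cleavages remain.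
- Comparison: it is stronger in not staking six bonds on one operation and in delivering ring D unprotected. The chosen strategy offers instead one reaction and one building block (6) for all three hindered ethers, and a much shorter path.

Alternative 2: The three C–O bonds of ring A (at its carbons 1, 3 and 5) are disconnected, and ring A is derived from the trichloroarene ligand of the cationic complex A5, [CpRu(η6-C6H3Cl3)]PF6 (divalent ruthenium). In the forward key step, in one pot, the trimeric phenol A6 as its aryloxide would displace the first chloride and two equivalents of sodium methoxide A7 the other two, giving complex A4.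
- For it: π-complexation activates an arene that has no ortho or para acceptor, which suits the all-meta pattern of ring A. The conditions are mild, and each oxygen introduced slows the next substitution, which helps to stop after one aryloxide.
- Against it: the bond made is the ether between ring A and B1, approached from the ring A side, which is the one unhindered ether carbon of the molecule; the chosen route makes this bond in step 6 from purchasable 7. The two difficult ethers are hidden inside A6, which is itself a hindered trimer with no route offered. Stoichiometric ruthenium, a decomplexation step and the cleavage of nine methyl ethers on an acid-sensitive product follow.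
- Comparison: it is stronger in mildness and in needing no oxidation. The chosen strategy addresses the bonds that are actually hard.

Alternative 3: Ring C is disconnected at C2–C3, C4–C5 and C1–C2 into the 4-aryloxy-3-ethoxycyclobutenone A9 (which carries rings A and B) and the aryl ethynyl ether A10 (ring D). In the forward key step, heating would open A9 to a vinylketene, which adds A10 in a 2+2 sense; the new cyclobutenone opens and closes by 6π electrocyclisation to the phenol A8.
- For it: the route is convergent. Both ether oxygens on ring C (at C1 and C4) come in on non-aromatic carbons, so ring C needs no hindered arylation, and the polarity of ketene and ynol ether fixes the regiochemistry. C2 and C6 arrive differentiated.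
- Against it: A9 and A10 are two different, sensitive fragments, each several steps from simple materials. A9 is a cyclobutenone with an aryloxy group on its sp3 carbon, and A10 is an ynol ether of a very electron-rich phenol. The ether between ring A and B1 inside A9 must still be made by other means, and A8 carries seven methyl ethers and one ethyl ether to cleave.
- Comparison: it is stronger in convergence and in needing no oxidation. The chosen strategy offers a threefold repetition of one simple displacement with a single block (6) and a neutral last step.

Key step: step 11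

Remark on the chemistry: 1 and 7 are assumed to be purchasable. Ring A is carried as its dibenzyl ether and the D4 acetal is removed by acid methanolysis within the key operation, so that the free polyphenol never meets a Lewis acid or a base; the methoxymethyl cation released there is taken up by the large excess of methanol as dimethoxymethane.

## Route

Step 1
Reactants: 1 4-fluoro-3,5-dimethylphenol
Product: 2 4-fluoro-3,5-dimethylphenyl acetate
Conditions: Ac2O, pyridine, DMAP (cat.), CH2Cl2, 0 °C to rt
Reagents that add atoms: acetic anhydride, CC(=O)OC(C)=O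
Why: O-acylation of a phenol; the acetate lowers the electron density of the ring so that the radical bromination of step 2 goes to the methyl groups and not to the ring, and it tolerates HBr.

Step 2
Reactants: 2 4-fluoro-3,5-dimethylphenyl acetate
Product: 3 3,5-bis(dibromomethyl)-4-fluorophenyl acetate
Conditions: NBS (4.6 equiv), AIBN (cat.), PhCF3, reflux, visible light
Reagents that add atoms: N-bromosuccinimide, O=C1CCC(=O)N1Br
Why: Wohl–Ziegler benzylic bromination; each methyl group takes two bromines under forcing conditions, while a third is held back by crowding and by the polar effect of the two bromines already present.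

Step 3
Reactants: 3 3,5-bis(dibromomethyl)-4-fluorophenyl acetate
Product: 4 4-fluoro-3,5-diformylphenyl acetate
Conditions: AgNO3 (4.4 equiv), acetone/H2O, 55 °C, dark
Reagents that add atoms: water, O
Why: Silver-assisted hydrolysis of benzal bromides to aldehydes; the ring, deactivated by fluorine and two formyl groups, should not react with the dilute nitric acid formed, and the aryl acetate is kept so that no free phenol is exposed to it.

Step 4
Reactants: 4 4-fluoro-3,5-diformylphenyl acetate
Product: 5 2-fluoro-5-hydroxyisophthalaldehyde
Conditions: 3 M HCl, THF, 55 °C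
Reagents that add atoms: none
Why: Acid-catalysed ester hydrolysis; acid is used rather than alkoxide because the C–F bond between two formyl groups is open to displacement by oxygen nucleophiles in base.

Step 5
Reactants: 5 2-fluoro-5-hydroxyisophthalaldehyde
Product: 6 2-fluoro-5-(methoxymethoxy)isophthalaldehyde
Conditions: MOMCl, i-Pr2NEt, CH2Cl2, 0 °C to rt
Reagents that add atoms: chloromethyl methyl ether, COCCl
Why: O-alkylation of an acidic phenol with an α-chloro ether; the hindered amine cannot attack the C–F bond, and the phenoxide, being para to fluorine, deactivates its own ring toward substitution.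

Step 6
Reactants: 6 2-fluoro-5-(methoxymethoxy)isophthalaldehyde; 7 3,5-bis(benzyloxy)phenol
Product: 8 2-[3,5-bis(benzyloxy)phenoxy]-5-(methoxymethoxy)isophthalaldehyde
Conditions: K2CO3, DMF, 60 °C
Reagents that add atoms: none
Why: Nucleophilic aromatic substitution by addition–elimination; the aryloxide of 7 adds at the fluorine-bearing carbon, both ortho formyl groups take up the charge of the Meisenheimer adduct, and fluoride leaves; in DMF the aryloxide reacts at oxygen.

Step 7
Reactants: 8 2-[3,5-bis(benzyloxy)phenoxy]-5-(methoxymethoxy)isophthalaldehyde
Product: 9 2-[3,5-bis(benzyloxy)phenoxy]-5-hydroxyisophthalaldehyde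
Conditions: conc. HCl, i-PrOH/THF, 45 °C
Reagents that add atoms: none
Why: Acid-catalysed acetal cleavage with an electron-poor phenol as leaving group; the secondary alcohol traps the methoxymethyl cation as a formal, so it does not alkylate ring A, and it does not acetalise the aldehydes; benzyl and diaryl ethers are inert.

Step 8
Reactants: 9 2-[3,5-bis(benzyloxy)phenoxy]-5-hydroxyisophthalaldehyde; 6 2-fluoro-5-(methoxymethoxy)isophthalaldehyde
Product: 10 2-{4-[3,5-bis(benzyloxy)phenoxy]-3,5-diformylphenoxy}-5-(methoxymethoxy)isophthalaldehyde
Conditions: K2CO3, DMF, 65 °C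
Reagents that add atoms: none
Why: The same SNAr; the phenoxide of 9 is para to an ether oxygen and only meta to its formyl groups, so it remains a good nucleophile, and the C–F carbon of 6 is attacked much faster than the formyl-flanked ether carbon already present, which carries a poorer leaving group.

Step 9
Reactants: 10 2-{4-[3,5-bis(benzyloxy)phenoxy]-3,5-diformylphenoxy}-5-(methoxymethoxy)isophthalaldehyde
Product: 11 2-{4-[3,5-bis(benzyloxy)phenoxy]-3,5-diformylphenoxy}-5-hydroxyisophthalaldehyde
Conditions: conc. HCl, i-PrOH/THF, 45 °C
Reagents that add atoms: none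
Why: Acid-catalysed acetal cleavage as in step 7, with the cation again trapped by the alcohol.

Step 10
Reactants: 11 2-{4-[3,5-bis(benzyloxy)phenoxy]-3,5-diformylphenoxy}-5-hydroxyisophthalaldehyde; 6 2-fluoro-5-(methoxymethoxy)isophthalaldehyde
Product: 12 2-(4-{4-[3,5-bis(benzyloxy)phenoxy]-3,5-diformylphenoxy}-3,5-diformylphenoxy)-5-(methoxymethoxy)isophthalaldehyde
Conditions: K2CO3, DMF, 65 °C
Reagents that add atoms: none
Why: Third SNAr of the same kind, forming C4–O–D1; moderate temperature and one equivalent of base keep aryloxide exchange at B1 and C1 slow relative to fluoride displacement.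

Step 11
Reactants: 12 2-(4-{4-[3,5-bis(benzyloxy)phenoxy]-3,5-diformylphenoxy}-3,5-diformylphenoxy)-5-(methoxymethoxy)isophthalaldehyde
Product: 15 2-(4-{4-[3,5-bis(benzyloxy)phenoxy]-3,5-dihydroxyphenoxy}-3,5-dihydroxyphenoxy)benzene-1,3,5-triol, via hexaformate 13 (not isolated), via hexaphenol D4 methoxymethyl ether 14 (not isolated)
Conditions: mCPBA (10 equiv), Na2HPO4, CH2Cl2, 0 °C to rt; aq. Na2S2O3, then cold NaH2PO4/Na2HPO4 buffer (pH 7) wash; then HCl (1.25 M in MeOH), argon, rt to 40 °C
Reagents that add atoms: meta-chloroperbenzoic acid, O=C(OO)c1cccc(Cl)c1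
Why: Baeyer–Villiger oxidation of aromatic aldehydes, the peracid counterpart of the Dakin reaction and a known route from ortho- and para-alkoxy- or aryloxybenzaldehydes to phenols, is applied here to six formyl groups at once. The peracid adds to each formyl carbon and, in the Criegee adduct, the ring carbon migrates from carbon to oxygen as the O–O bond breaks, which gives the aryl formate 13 and meta-chlorobenzoic acid. No ring is closed and no stereocentre is formed. The selectivity needed is aryl over hydride migration at all six sites (hydride migration would end as a carboxylic acid) and attack at the formyl groups in preference to the electron-rich ring A. Aryl migration is supported by the ether oxygen ortho to every formyl group, and once one formyl group of a ring has become a formyloxy group that ring is less electron-poor, so the second migration on it should be easier than the first. Solid Na2HPO4 takes up the acid so that neither the formates nor the acetal are cleaved while oxidant is present; rings B, C and D therefore stay masked as weakly donating esters, and ring A, whose ether oxygen is shared with an acceptor-substituted ring, is the only strongly activated arene exposed. After reductive removal of the excess peracid, HCl in methanol transfers the six formyl groups to the solvent (14) and then removes the D4 acetal as dimethoxymethane, which gives 15 without base and under argon.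

Step 12
Reactants: 15 2-(4-{4-[3,5-bis(benzyloxy)phenoxy]-3,5-dihydroxyphenoxy}-3,5-dihydroxyphenoxy)benzene-1,3,5-triol
Product: 16 tetraphlorethol C, 2-{4-[4-(3,5-dihydroxyphenoxy)-3,5-dihydroxyphenoxy]-3,5-dihydroxyphenoxy}benzene-1,3,5-triol
Conditions: H2 (1 atm), Pd/C (10%), THF/MeOH, rt, then filtration and evaporation under argon
Reagents that add atoms: none
Why: Hydrogenolysis of benzyl aryl ethers; neutral conditions leave diaryl ethers and the electron-rich rings untouched, and the only by-product is volatile.

## Compound list

1 | 4-fluoro-3,5-dimethylphenol | Cc1cc(O)cc(C)c1F | starting material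
2 | 4-fluoro-3,5-dimethylphenyl acetate | CC(=O)Oc1cc(C)c(F)c(C)c1 | intermediate
3 | 3,5-bis(dibromomethyl)-4-fluorophenyl acetate | CC(=O)Oc1cc(C(Br)Br)c(F)c(C(Br)Br)c1 | intermediate
4 | 4-fluoro-3,5-diformylphenyl acetate | CC(=O)Oc1cc(C=O)c(F)c(C=O)c1 | intermediate
5 | 2-fluoro-5-hydroxyisophthalaldehyde | O=Cc1cc(O)cc(C=O)c1F | intermediate
6 | 2-fluoro-5-(methoxymethoxy)isophthalaldehyde | COCOc1cc(C=O)c(F)c(C=O)c1 | intermediate
7 | 3,5-bis(benzyloxy)phenol | Oc1cc(OCc2ccccc2)cc(OCc2ccccc2)c1 | starting material
8 | 2-[3,5-bis(benzyloxy)phenoxy]-5-(methoxymethoxy)isophthalaldehyde | COCOc1cc(C=O)c(Oc2cc(OCc3ccccc3)cc(OCc3ccccc3)c2)c(C=O)c1 | intermediate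
9 | 2-[3,5-bis(benzyloxy)phenoxy]-5-hydroxyisophthalaldehyde | Oc1cc(C=O)c(Oc2cc(OCc3ccccc3)cc(OCc3ccccc3)c2)c(C=O)c1 | intermediate
10 | 2-{4-[3,5-bis(benzyloxy)phenoxy]-3,5-diformylphenoxy}-5-(methoxymethoxy)isophthalaldehyde | COCOc1cc(C=O)c(Oc2cc(C=O)c(Oc3cc(OCc4ccccc4)cc(OCc4ccccc4)c3)c(C=O)c2)c(C=O)c1 | intermediate
11 | 2-{4-[3,5-bis(benzyloxy)phenoxy]-3,5-diformylphenoxy}-5-hydroxyisophthalaldehyde | Oc1cc(C=O)c(Oc2cc(C=O)c(Oc3cc(OCc4ccccc4)cc(OCc4ccccc4)c3)c(C=O)c2)c(C=O)c1 | intermediate
12 | hexaaldehyde: 2-(4-{4-[3,5-bis(benzyloxy)phenoxy]-3,5-diformylphenoxy}-3,5-diformylphenoxy)-5-(methoxymethoxy)isophthalaldehyde | COCOc1cc(C=O)c(Oc2cc(C=O)c(Oc3cc(C=O)c(Oc4cc(OCc5ccccc5)cc(OCc5ccccc5)c4)c(C=O)c3)c(C=O)c2)c(C=O)c1 | intermediate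
13 | hexaformate (12 with each CHO replaced by OCHO) | COCOc1cc(OC=O)c(Oc2cc(OC=O)c(Oc3cc(OC=O)c(Oc4cc(OCc5ccccc5)cc(OCc5ccccc5)c4)c(OC=O)c3)c(OC=O)c2)c(OC=O)c1 | intermediate
14 | 2-(4-{4-[3,5-bis(benzyloxy)phenoxy]-3,5-dihydroxyphenoxy}-3,5-dihydroxyphenoxy)-5-(methoxymethoxy)benzene-1,3-diol | COCOc1cc(O)c(Oc2cc(O)c(Oc3cc(O)c(Oc4cc(OCc5ccccc5)cc(OCc5ccccc5)c4)c(O)c3)c(O)c2)c(O)c1 | intermediate
15 | 2-(4-{4-[3,5-bis(benzyloxy)phenoxy]-3,5-dihydroxyphenoxy}-3,5-dihydroxyphenoxy)benzene-1,3,5-triol | Oc1cc(O)c(Oc2cc(O)c(Oc3cc(O)c(Oc4cc(OCc5ccccc5)cc(OCc5ccccc5)c4)c(O)c3)c(O)c2)c(O)c1 | intermediate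
16 | tetraphlorethol C | Oc1cc(O)cc(Oc2c(O)cc(Oc3c(O)cc(Oc4c(O)cc(O)cc4O)cc3O)cc2O)c1 | target

## Step count and least certain steps

Total step count: 12. Longest linear sequence: 12 steps (1 to 16); 7 enters at step 6 and block 6 is used three times (steps 6, 8 and 10).

Step 11 (key step). The most likely failure is hydride instead of aryl migration at one or more of the six sites, above all at the first formyl group of each ring. There the ring is still electron-poor, and the ether oxygen, held between two ortho substituents, is twisted and donates less than in a simple ortho-alkoxybenzaldehyde. Any leak per site is multiplied by six. A second risk is over-oxidation of ring A under the large excess of peracid. Fallback, setting out from 12: addition of MeMgBr (THF, −78 °C) to all six formyl groups should give the hexakis(1-hydroxyethyl) compound F1 (diastereomer mixture, of no consequence), and Dess–Martin oxidation the hexaacetyl compound F2. Baeyer–Villiger oxidation of aryl methyl ketones (mCPBA, or buffered CF3CO3H) has only methyl as competitor for migration and should give the hexaacetate F3. HCl in methanol then cleaves the acetates and the acetal and returns to the route at 15. If over-oxidation rather than migratory preference is the problem, dividing the oxidations as described under step 10 also applies.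

Step 10 (and step 8 by analogy). Aryloxide exchange may occur at the formyl-activated ether carbons B1 and C1 of 11 or 12 under attack by the phenoxide of 11, which would scramble chain lengths. The displacement itself is also slowed by the acetal oxygen para to fluorine. Fallback, setting out from 10: the four formyl groups are oxidised before the last coupling (mCPBA, Na2HPO4, CH2Cl2), which gives the tetraformate F4 (not isolated), and Et3N in degassed methanol gives the tetraphenol F5. BnBr and K2CO3 give the tetrabenzyl ether F6 (six benzyl ethers in all), and HCl in i-PrOH/THF the phenol F7. The nucleophile F7 has no activated ether carbon, and exchange at D1 of the product is degenerate. Coupling with 6 (K2CO3, DMF) should give the dialdehyde F8. mCPBA and then HCl in methanol give the triphenol F10 through the diformate F9 (not isolated), and hydrogenolysis (H2, Pd/C) returns to the route at 16.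

Step 2. Bromination may be non-uniform, stopping at tribromide stages or running on to a tribromomethyl group, so that hydrolysis gives mixtures at the wrong oxidation level. Fallback, setting out from 2: bromination is stopped at one bromine per methyl group (NBS, 2.1 equiv), which gives 3,5-bis(bromomethyl)-4-fluorophenyl acetate F11. Kornblum-type oxidation with N-methylmorpholine N-oxide in MeCN converts both bromomethyl groups into formyl groups and returns to the route at 4.

Step 12. The reaction itself is expected to be clean; the risk is autoxidation of the free nonaphenol, and its loss on the catalyst support, during filtration, concentration and chromatography. Fallback, setting out from 15: after hydrogenolysis the filtrate is not taken to the free phenol but acetylated directly (Ac2O, pyridine) to the nonaacetate F12, which is stable and can be purified. HCl in methanol under argon then releases 16.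

## Further compounds

F1 | step 11 | hexakis(1-hydroxyethyl) analogue of 12 (each CHO replaced by CH(OH)CH3, diastereomer mixture) | COCOc1cc(C(C)O)c(Oc2cc(C(C)O)c(Oc3cc(C(C)O)c(Oc4cc(OCc5ccccc5)cc(OCc5ccccc5)c4)c(C(C)O)c3)c(C(C)O)c2)c(C(C)O)c1
F2 | step 11 | hexaacetyl analogue of 12 (each CHO replaced by COCH3) | COCOc1cc(C(C)=O)c(Oc2cc(C(C)=O)c(Oc3cc(C(C)=O)c(Oc4cc(OCc5ccccc5)cc(OCc5ccccc5)c4)c(C(C)=O)c3)c(C(C)=O)c2)c(C(C)=O)c1
F3 | step 11 | hexaacetate of 14 | COCOc1cc(OC(C)=O)c(Oc2cc(OC(C)=O)c(Oc3cc(OC(C)=O)c(Oc4cc(OCc5ccccc5)cc(OCc5ccccc5)c4)c(OC(C)=O)c3)c(OC(C)=O)c2)c(OC(C)=O)c1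
F4 | step 10 | tetraformate (10 with each CHO replaced by OCHO) | COCOc1cc(OC=O)c(Oc2cc(OC=O)c(Oc3cc(OCc4ccccc4)cc(OCc4ccccc4)c3)c(OC=O)c2)c(OC=O)c1
F5 | step 10 | 2-{4-[3,5-bis(benzyloxy)phenoxy]-3,5-dihydroxyphenoxy}-5-(methoxymethoxy)benzene-1,3-diol | COCOc1cc(O)c(Oc2cc(O)c(Oc3cc(OCc4ccccc4)cc(OCc4ccccc4)c3)c(O)c2)c(O)c1
F6 | step 10 | 1,3-bis(benzyloxy)-2-{3,5-bis(benzyloxy)-4-[3,5-bis(benzyloxy)phenoxy]phenoxy}-5-(methoxymethoxy)benzene | COCOc1cc(OCc2ccccc2)c(Oc2cc(OCc3ccccc3)c(Oc3cc(OCc4ccccc4)cc(OCc4ccccc4)c3)c(OCc3ccccc3)c2)c(OCc2ccccc2)c1
F7 | step 10 | 3,5-bis(benzyloxy)-4-{3,5-bis(benzyloxy)-4-[3,5-bis(benzyloxy)phenoxy]phenoxy}phenol | Oc1cc(OCc2ccccc2)c(Oc2cc(OCc3ccccc3)c(Oc3cc(OCc4ccccc4)cc(OCc4ccccc4)c3)c(OCc3ccccc3)c2)c(OCc2ccccc2)c1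
F8 | step 10 | 2-(3,5-bis(benzyloxy)-4-{3,5-bis(benzyloxy)-4-[3,5-bis(benzyloxy)phenoxy]phenoxy}phenoxy)-5-(methoxymethoxy)isophthalaldehyde | COCOc1cc(C=O)c(Oc2cc(OCc3ccccc3)c(Oc3cc(OCc4ccccc4)c(Oc4cc(OCc5ccccc5)cc(OCc5ccccc5)c4)c(OCc4ccccc4)c3)c(OCc3ccccc3)c2)c(C=O)c1
F9 | step 10 | diformate (F8 with each CHO replaced by OCHO) | COCOc1cc(OC=O)c(Oc2cc(OCc3ccccc3)c(Oc3cc(OCc4ccccc4)c(Oc4cc(OCc5ccccc5)cc(OCc5ccccc5)c4)c(OCc4ccccc4)c3)c(OCc3ccccc3)c2)c(OC=O)c1
F10 | step 10 | 2-(3,5-bis(benzyloxy)-4-{3,5-bis(benzyloxy)-4-[3,5-bis(benzyloxy)phenoxy]phenoxy}phenoxy)benzene-1,3,5-triol | Oc1cc(O)c(Oc2cc(OCc3ccccc3)c(Oc3cc(OCc4ccccc4)c(Oc4cc(OCc5ccccc5)cc(OCc5ccccc5)c4)c(OCc4ccccc4)c3)c(OCc3ccccc3)c2)c(O)c1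
F11 | step 2 | 3,5-bis(bromomethyl)-4-fluorophenyl acetate | CC(=O)Oc1cc(CBr)c(F)c(CBr)c1
F12 | step 12 | nonaacetate of 16 | CC(=O)Oc1cc(OC(C)=O)c(Oc2cc(OC(C)=O)c(Oc3cc(OC(C)=O)c(Oc4cc(OC(C)=O)cc(OC(C)=O)c4)c(OC(C)=O)c3)c(OC(C)=O)c2)c(OC(C)=O)c1
A1 | alternative 1 | dimethyl 5-{4-[4-(3,5-dimethoxyphenoxy)-3,5-dimethoxyphenoxy]-3,5-dimethoxyphenoxy}-2,4,6-trihydroxybenzene-1,3-dicarboxylate | COC(=O)c1c(O)c(C(=O)OC)c(O)c(Oc2cc(OC)c(Oc3cc(OC)c(Oc4cc(OC)cc(OC)c4)c(OC)c3)c(OC)c2)c1O
A2 | alternative 1 | dimethyl 2-{4-[4-(3,5-dimethoxyphenoxy)-3,5-dimethoxyphenoxy]-3,5-dimethoxyphenoxy}propanedioate | COC(=O)C(Oc1cc(OC)c(Oc2cc(OC)c(Oc3cc(OC)cc(OC)c3)c(OC)c2)c(OC)c1)C(=O)OC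
A3 | alternative 1 | dimethyl 3-oxopentanedioate | COC(=O)CC(=O)CC(=O)OC
A4 | alternative 2 | [CpRu(η6-arene)]PF6 complex of the nona-O-methyl ether of 16, metal on ring A (separated components) | COc1cc(OC)cc(Oc2c(OC)cc(Oc3c(OC)cc(Oc4c(OC)cc(OC)cc4OC)cc3OC)cc2OC)c1.[CH-]1C=CC=C1.[Ru+2].F[P-](F)(F)(F)(F)F
A5 | alternative 2 | [CpRu(η6-C6H3Cl3)]PF6 (separated components) | Clc1cc(Cl)cc(Cl)c1.[CH-]1C=CC=C1.[Ru+2].F[P-](F)(F)(F)(F)F
A6 | alternative 2 | 4-[2,6-dimethoxy-4-(2,4,6-trimethoxyphenoxy)phenoxy]-2,6-dimethoxyphenol | Oc1c(OC)cc(Oc2c(OC)cc(Oc3c(OC)cc(OC)cc3OC)cc2OC)cc1OC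
A7 | alternative 2 | sodium methoxide | C[O-].[Na+]
A8 | alternative 3 | 2-[4-(3,5-dimethoxyphenoxy)-3,5-dimethoxyphenoxy]-3-ethoxy-5-(2,4,6-trimethoxyphenoxy)phenol | COc1cc(OC)cc(Oc2c(OC)cc(Oc3c(O)cc(Oc4c(OC)cc(OC)cc4OC)cc3OCC)cc2OC)c1
A9 | alternative 3 | 4-[4-(3,5-dimethoxyphenoxy)-3,5-dimethoxyphenoxy]-3-ethoxycyclobut-2-en-1-one (racemic) | CCOC1=CC(=O)C1Oc1cc(OC)c(Oc2cc(OC)cc(OC)c2)c(OC)c1
A10 | alternative 3 | 2-(ethynyloxy)-1,3,5-trimethoxybenzene | C#COc1c(OC)cc(OC)cc1OC
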